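## Structural features

Kanzonol L is an isoflavone: a benzene ring (ring A) fused to a 4-pyranone (ring C) that carries a second benzene ring (ring B) at C3, and ring B is fused through C2'–O and C3'–C to a 2,2-dimethyl-2H-pyran (ring D). Ring A is hexasubstituted, with hydroxyls on C5 and C7 and 3-methylbut-2-enyl (prenyl) chains on C6 and C8. Ring B carries four contiguous substituents: the C3 link on C1', the ring D oxygen on C2', the ring D vinyl carbon C4'' on C3' and a hydroxyl on C4'. There is no stereocentre, so every selectivity problem is one of regiochemistry. The fragile parts are the two prenyl double bonds (each flanked by phenolic oxygens and prone to acid-induced closure to chromans), the electron-rich styrene-like C3''=C4'' bond of ring D, and the oxidisable polyphenol; hydrogenation, strong Lewis acids and electrophilic oxidants are excluded once these groups are present. The real difficulty is double: ring D must be fused in the angular sense, with its oxygen on C2' beside the C1'–C3 bond and not on C4', and the fully substituted ring A must be bonded to C4 without exposing prenyl groups to Friedel–Crafts conditions. The key step exploits the fact that the ring D oxygen and the ring D carbon sit on the adjacent atoms C2' and C3', directly beside the C4' oxygen: C2' and C3' become the two carbons of an aryne that the C4' alkoxy group polarises, so that an aldehyde oxygen goes to C2' and the aldehyde carbon to C3'. Before ring C is closed, ring A has two equivalent oxygens ortho to the carbonyl, so closure of ring C cannot give regioisomers.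

## Logic of the disconnections

29 ⇒ 28. The O1–C2 bond of ring C and the four O–CH2 bonds of the phenol-protecting acetals are cut together. 28 already holds every carbon of 29 and closes ring C by itself once an oxygen ortho to the carbonyl is free, so the acid-sensitive polyphenol appears only in the last operation. The gain is a neutral, non-phenolic precursor. The demand is that one mild protic treatment cleaves four acetals and triggers addition–elimination without protonating the prenyl or chromene double bonds.

28 ⇒ 27. The C2=C3 bond is cut, removing the one-carbon unit C2. This leaves a deoxybenzoin-type ketone whose only acidic CH2 is the future C3. The gain is that C2 comes from a cheap amide acetal. The demand is condensation at the α-carbon of a hindered ketone, which is easier while no phenol is free.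

27 ⇒ 26 ⇒ 23 + 16. The C4–C4a bond is cut, with 26 as the alcohol-level relay. Making this bond from a nucleophilic ring A and an electrophilic C4 avoids Lewis-acid acylation of a prenylated, acetal-protected arene. The gain is convergence: 23 holds ring A with both prenyl groups, and 16 holds rings B and D with C3 and C4. The demand is that a hindered, basic aryl metal adds to an enolisable aldehyde, and that the following oxidation spares three kinds of alkene.

23 ⇒ 21 ⇒ 18 ⇒ 17 + 19. The two aryl–CH2 bonds of the prenyl groups and the three O–CH2 bonds of the acetals are cut. Every ring position of 18 and 21 lies between two coordinating ether oxygens and can be lithiated in turn. The gain is a return to 17 and 19 with unambiguous placement of the chains. The demand is that ring lithiation outruns deprotonation of a prenyl CH2 and that alkylation occurs at the primary carbon of 19.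

16 ⇒ 15. This is a functional group change only: the aldehyde carbon is stored as its dimethyl acetal, because a free arylacetaldehyde would not survive fluoride and an aryne. The demand is hydrolysis of one acetal in the presence of a second, slower one.

15 ⇒ 10 + 11. The C2'–O, C3'–C4'' and O–C2'' bonds are cut, which removes ring D in one stroke. Both ring D bonds to ring B lie on adjacent carbons and can be traced to an aryne and the C=O of an enal. The gain is three bonds and one ring, leaving a tetrasubstituted benzene and a five-carbon aldehyde. The demand is regioselective addition of oxygen to C2', which the C4' alkoxy group must enforce.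

10 ⇒ 8 (through 9). The acetal carbon is traced back to the internal alkene carbon of an allyl group. The acetal is made only after the neighbouring oxygen is a triflate, because a free phenol ortho to the chain would capture the aldehyde as a cyclic acetal. The demand is that ozone cleaves the alkene and spares the arene and the C–Si bond.

8 ⇒ 5 (through 6 and 7). The C3'–Si and O–S bonds are cut. An ortho-silyl aryl triflate comes from an ortho-bromophenol by O-silylation, halogen–lithium exchange with O→C silyl shift, and triflation. The demand is that bromine–lithium exchange is faster than any deprotonation.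

5 ⇒ 4 ⇒ 3 ⇒ 1 + 2. The C1'–CH2 bond is cut by a retro-Claisen step, then the O–CH2 acetal bond and the O–allyl bond. The rearrangement delivers the chain to the only free ortho carbon and at the same time unveils the phenol that becomes the triflate, so the two oxygens of 1 are told apart by construction. The demand is mono-alkylation of symmetric 1.

## Other disconnections considered

Alternative 1: The cut runs through C3–C4 and O1–C2, so ring C is the last ring formed and ring A arrives as an aroyl unit. In the forward step enamine A2 would be acylated at its β-carbon (the future C3) by aroyl chloride A3. Carbonate in methanol would then remove the aryl acetates, and an ortho phenoxide would add to C2 and expel the amine, giving A1, the C4'-O-silyl ether of the target, which fluoride would unmask.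
- In favour: ring C closes under basic conditions, ring A is symmetric so either phenoxide gives the same product, and no acid ever meets the prenyl groups.
- Against: A3 is a di-ortho-substituted, electron-rich aroyl chloride derived from a decarboxylation-prone trihydroxybenzoic acid. C-acylation of a conjugated β-aryl enamine by so hindered an electrophile competes with N-acylation and with acyl transfer from the aryl acetates. A silyl ether on the C4' oxygen could not pass through a fluoride-triggered aryne, so A2 would need a protecting-group exchange after 15 or a different origin for ring D.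
- Comparison: on protecting-group safety the alternative is the better plan. On convergence the two are equal. On step economy after fragment union it is better (two operations against the four of steps 11–14), but the carboxylation, acetylation and chloride formation needed for A3 give this back, so the totals are similar. Mechanistically its key step forms two bonds and ring C by a hindered acylation. The chosen key step forms three bonds and ring D on a small, cheap arene, where failure costs little.

Alternative 2: The cut removes ring B itself: C2'–C3', C4'–C5' and C1'–C2' are disconnected, leaving chromone diazoketone A5 and siloxyalkyne A6. In the forward step irradiation of A5 would give a vinylketene by Wolff rearrangement. The ketene would add A6, and the vinylcyclobutenone would open and reclose by 6π electrocyclisation to give A4, with a free C2' hydroxyl, a C3' prenyl group and a silylated C4' oxygen (Danheiser benzannulation).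
- In favour: the substitution pattern of ring B follows from connectivity alone, the two ring B oxygens emerge already differentiated, and no organometallic reagent is needed.
- Against: ring D is not formed. It would have to be closed afterwards by dehydrogenative cyclisation of the C3' prenyl group onto the C2' hydroxyl with a quinone-type oxidant, which must discriminate between three prenyl groups. A5 has to be built on a chromone whose C2=C3 bond is itself reactive towards diazoalkanes and nucleophiles. The photolysis is run on a strongly absorbing chromone carrying alkenes that can intercept a ketene. The most valuable intermediate, with rings A and C fully dressed, is carried through the riskiest steps.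
- Comparison: on regiocontrol the alternative is the better plan, since nothing depends on the polarisation of an aryne. On bonds formed the two are equal in number (three each), and the alternative's are all C–C bonds. On step economy and convergence the chosen plan is better: its key step closes ring D directly, while the alternative still needs ring D closure and removal of three protecting groups after a longer linear sequence.

Alternative 3: The cut is at the two aryl–CH2 bonds of the C6 and C8 prenyl groups. The precursor is the symmetric deoxybenzoin A8, whose two oxygens ortho to the carbonyl carry 1,1-dimethylallyl groups. On heating each ether would undergo a [3,3] shift to its only free ortho carbon, giving A7; no ring is closed.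
- In favour: both prenyl groups are placed by intramolecular delivery with complete positional certainty, no lithiation is run in the presence of a prenyl group, and the ring B half of A8 is the same chromene as in 15, so the plan is compatible with the chosen key step.
- Against: tertiary allyl ethers must be installed on two chelated phenols ortho to a ketone, normally through propargylic ethers and semi-hydrogenation in the presence of the chromene double bond. Such ethers also lose the allyl group by elimination or migrate further to the para position. The symmetric deoxybenzoin still has to be made by attaching C4 to a phloroglucinol ring, the same problem the chosen route solves with an aryl metal. After A7, ring C must still be closed and two acetals removed with acid, as in the chosen plan.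
- Comparison: on positional certainty of the prenyl groups the alternative is the better plan. On the final acid deprotection the two are equal. On step economy the chosen plan is better, because two lithiation–alkylation steps replace two etherifications, a reduction and the rearrangement. As a key step the rearrangement adds two C–C bonds but builds neither a ring nor the hard part of the skeleton.

Key step: step 6

Remark 1: 10 and 15 map atom for atom onto C1'–C6' of 29 (triflate carbon = C2', silyl carbon = C3', acetal chain on C1', methoxymethoxy on C4'); their structures need no correction and are kept unchanged.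

Remark 2 (assumption): the aryl methoxymethyl ether is taken to survive the brief dilute-acid hydrolysis of step 7, because a formaldehyde-derived acetal ionises much more slowly than an aldehyde dimethyl acetal.

Remark 3: three weak points on the way to and from the key step are removed.
- The two oxygens are differentiated before the Claisen rearrangement, not by selective protection of a diol.
- The acetal is made only after the phenol is a triflate, since a free ortho phenol would capture the aldehyde as a cyclic acetal.
- Ring A is joined as an aryl-metal nucleophile and not by Lewis-acid acylation, which prenyl groups, the chromene and the acetal protecting group would not survive.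

## Route

Step 1
Reactants: 1 2-bromoresorcinol (2-bromobenzene-1,3-diol); 2 allyl bromide (3-bromoprop-1-ene)
Product: 3 3-(allyloxy)-2-bromophenol
Conditions: K2CO3 (1.0 equiv), 2 (1.0 equiv), acetone, reflux
Reagents that add atoms: none
Why: Williamson etherification; the two hydroxyls of 1 are equivalent, and with one equivalent each of base and 2 the mono-ether should predominate, the bis-ether and unchanged 1 being separated and 1 recycled.

Step 2
Reactants: 3 3-(allyloxy)-2-bromophenol
Product: 4 1-(allyloxy)-2-bromo-3-(methoxymethoxy)benzene
Conditions: NaH, MOMCl, DMF, 0 °C → rt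
Reagents that add atoms: chloromethyl methyl ether, COCCl
Why: O-alkylation of the sodium phenoxide by the alkoxymethyl chloride; placing the methoxymethyl group before the rearrangement means no selective protection of a diol is needed later.

Step 3
Reactants: 4 1-(allyloxy)-2-bromo-3-(methoxymethoxy)benzene
Product: 5 6-allyl-2-bromo-3-(methoxymethoxy)phenol
Conditions: PhNEt2, 190 °C, argon
Reagents that add atoms: none
Why: Aromatic Claisen rearrangement ([3,3] shift then tautomerisation); one ortho carbon carries bromine, so the allyl group should go to the free one (the future C1'), and the phenol that appears is the one destined to become the triflate.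

Step 4
Reactants: 5 6-allyl-2-bromo-3-(methoxymethoxy)phenol
Product: 8 6-allyl-3-(methoxymethoxy)-2-(trimethylsilyl)phenyl trifluoromethanesulfonate, via trimethylsilyl ether 6 (not isolated), via lithium phenoxide 7 (not isolated)
Conditions: HMDS, THF, 70 °C, then evaporation; n-BuLi, THF, −78 °C; Tf2O, −78 °C → 0 °C
Reagents that add atoms: hexamethyldisilazane, C[Si](C)(C)N[Si](C)(C)C; trifluoromethanesulfonic anhydride, O=S(=O)(OS(=O)(=O)C(F)(F)F)C(F)(F)F
Why: O-silylation gives 6; bromine–lithium exchange (faster than any deprotonation at −78 °C) is followed by a 1,3 O→C silyl shift (retro-Brook rearrangement) to phenoxide 7, which is trapped as the triflate; the allyl and methoxymethyl groups are inert to each reagent.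

Step 5
Reactants: 8 6-allyl-3-(methoxymethoxy)-2-(trimethylsilyl)phenyl trifluoromethanesulfonate
Product: 10 6-(2,2-dimethoxyethyl)-3-(methoxymethoxy)-2-(trimethylsilyl)phenyl trifluoromethanesulfonate, via aldehyde 9 (not isolated)
Conditions: O3, CH2Cl2/MeOH, −78 °C; Me2S, −78 °C → rt; then HC(OMe)3, PPTS (cat.), MeOH, rt
Reagents that add atoms: trimethyl orthoformate, COC(OC)OC; methanol, CO
Why: Ozonolysis of the only alkene with reductive work-up, then acid-catalysed acetalisation driven by the orthoformate; because the phenol oxygen is already a triflate the aldehyde cannot close to a cyclic acetal, and the electron-poor aryl triflate, the C–Si bond and the aryl acetal should tolerate ozone at low temperature and pyridinium catalysis.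

Step 6
Reactants: 10 6-(2,2-dimethoxyethyl)-3-(methoxymethoxy)-2-(trimethylsilyl)phenyl trifluoromethanesulfonate; 11 3-methylbut-2-enal
Product: 15 8-(2,2-dimethoxyethyl)-5-(methoxymethoxy)-2,2-dimethyl-2H-chromene, via aryne 12 (not isolated), via benzoxete 13 (not isolated), via o-quinone methide 14 (not isolated)
Conditions: CsF (3 equiv), 11 (5 equiv), MeCN, rt → 40 °C, slow addition of 10
Reagents that add atoms: none
Why: Fluoride attacks silicon and the triflate leaves, giving aryne 12 across C2'–C3'. The carbonyl oxygen of 11 adds to C2' and the resulting C3' aryl anion closes on the carbonyl carbon, a stepwise formal [2+2] that gives benzoxete 13. Strain drives 4π electrocyclic opening to o-quinone methide 14, whose O=C2'–C3'=C4''–C3''=C2'' unit closes ring D by thermal oxa-6π electrocyclisation, the gem-dimethyl carbon ending on oxygen because it is the only terminus available. The closest known reaction type is the coupling of arynes from ortho-silylaryl triflates with α,β-unsaturated aldehydes to give 2H-chromenes. Ring D is therefore closed by 6π electrocyclisation, and no stereocentre survives, since the benzoxete carbon is planarised on opening. The selectivity needed is addition of oxygen to C2' and not C3': the C4' methoxymethoxy group polarises the aryne by induction, so attack at the remote carbon C2' places the developing carbanion on C3' next to that oxygen, and the primary alkyl chain on C1' is too small to override this. Intermolecular capture must also outrun attack of an acetal oxygen of the side chain on C2', which the low nucleophilicity of acetal oxygen and the excess of 11 should secure; the acetal, the aryl ether and the new chromene are inert to CsF.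

Step 7
Reactants: 15 8-(2,2-dimethoxyethyl)-5-(methoxymethoxy)-2,2-dimethyl-2H-chromene
Product: 16 2-[5-(methoxymethoxy)-2,2-dimethyl-2H-chromen-8-yl]acetaldehyde
Conditions: aq. HCl (1 M), THF, 0 °C → rt, short reaction time; used crude
Reagents that add atoms: water, O
Why: Acid-catalysed acetal hydrolysis; the aldehyde dimethyl acetal ionises far faster than the aryl methoxymethyl ether, so brief exposure to dilute acid should unmask only the aldehyde, which is used at once because arylacetaldehydes enolise and self-condense.

Step 8
Reactants: 17 phloroglucinol (benzene-1,3,5-triol)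
Product: 18 1,3,5-tris(methoxymethoxy)benzene
Conditions: NaH, MOMCl, DMF, 0 °C → rt
Reagents that add atoms: chloromethyl methyl ether, COCCl
Why: Threefold O-alkylation of the phenoxide by the hard alkoxymethyl chloride; the three ethers later act as ortho-directing groups and are removed together with the one on ring B.

Step 9
Reactants: 18 1,3,5-tris(methoxymethoxy)benzene; 19 prenyl bromide (1-bromo-3-methylbut-2-ene)
Product: 21 1,3,5-tris(methoxymethoxy)-2-(3-methylbut-2-en-1-yl)benzene, via aryllithium 20 (not isolated)
Conditions: n-BuLi, THF, 0 °C; then 19, −78 °C → rt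
Reagents that add atoms: none
Why: Directed ortho-metalation; every ring hydrogen of 18 lies between two methoxymethoxy groups, so n-BuLi gives 20, which should be alkylated by the primary allylic bromide at its CH2 end (SN2).

Step 10
Reactants: 21 1,3,5-tris(methoxymethoxy)-2-(3-methylbut-2-en-1-yl)benzene; 19 prenyl bromide
Product: 23 1,3,5-tris(methoxymethoxy)-2,4-bis(3-methylbut-2-en-1-yl)benzene, via aryllithium 22 (not isolated)
Conditions: n-BuLi, THF, 0 °C; then 19, −78 °C → rt
Reagents that add atoms: none
Why: Second directed ortho-metalation; the two remaining ring hydrogens of 21 are equivalent and each is flanked by two coordinating ethers, which should make ring lithiation faster than deprotonation of the prenyl CH2, and alkylation as in step 9 gives the 2,4-dialkylated arene.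

Step 11
Reactants: 23 1,3,5-tris(methoxymethoxy)-2,4-bis(3-methylbut-2-en-1-yl)benzene; 16 2-[5-(methoxymethoxy)-2,2-dimethyl-2H-chromen-8-yl]acetaldehyde
Product: 26 2-[5-(methoxymethoxy)-2,2-dimethyl-2H-chromen-8-yl]-1-[2,4,6-tris(methoxymethoxy)-3,5-bis(3-methylbut-2-en-1-yl)phenyl]ethan-1-ol (racemic), via aryllithium 24 (not isolated), via arylcerium dichloride 25 (not isolated)
Conditions: n-BuLi, THF, 0 °C; CeCl3 (anhydrous), THF, −78 °C; then 16, −78 °C; H2O
Reagents that add atoms: none
Why: Directed lithiation of the last ring position, transmetalation to the weakly basic, oxophilic organocerium and 1,2-addition to the aldehyde; organocerium addition is the standard answer to an enolisable carbonyl partner, and the carbinol centre forms as a racemate that step 12 removes.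

Step 12
Reactants: 26 the secondary alcohol of step 11
Product: 27 2-[5-(methoxymethoxy)-2,2-dimethyl-2H-chromen-8-yl]-1-[2,4,6-tris(methoxymethoxy)-3,5-bis(3-methylbut-2-en-1-yl)phenyl]ethan-1-one
Conditions: Dess–Martin periodinane, pyridine, CH2Cl2, 0 °C → rt
Reagents that add atoms: none
Why: Dess–Martin oxidation of a secondary benzylic alcohol under buffered conditions that leave the trisubstituted alkenes, the chromene and the four acetals untouched.

Step 13
Reactants: 27 the ketone of step 12
Product: 28 3-(dimethylamino)-2-[5-(methoxymethoxy)-2,2-dimethyl-2H-chromen-8-yl]-1-[2,4,6-tris(methoxymethoxy)-3,5-bis(3-methylbut-2-en-1-yl)phenyl]prop-2-en-1-one (alkene geometry not controlled)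
Conditions: Me2NCH(OMe)2, toluene, 90 °C
Reagents that add atoms: N,N-dimethylformamide dimethyl acetal, COC(OC)N(C)C
Why: Condensation of the only acidic CH2 (between carbonyl and aryl) with the amide acetal gives the enaminone and installs C2; with every phenol still masked no O-methylation can compete, and the alkene geometry is lost on ring closure.

Step 14
Reactants: 28 the enaminone of step 13
Product: 29 Kanzonol L, 5,7-dihydroxy-3-(5-hydroxy-2,2-dimethyl-2H-chromen-8-yl)-6,8-bis(3-methylbut-2-en-1-yl)-4H-chromen-4-one
Conditions: HCl (about 1 M in MeOH), rt → 40 °C
Reagents that add atoms: none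
Why: Methanolic acid transfers the four methoxymethyl groups to methanol; once one of the two equivalent oxygens ortho to the carbonyl is free it adds to the enaminone β-carbon and dimethylamine is expelled (addition–elimination, 6-endo closure of ring C), and the symmetry of ring A allows only one isoflavone. Dilute acid near room temperature is the usual way to unmask prenylated phenols without addition of the phenol to the prenyl double bond.

## Compound list

1 | 2-bromoresorcinol (2-bromobenzene-1,3-diol) | Oc1cccc(O)c1Br | starting material
2 | allyl bromide (3-bromoprop-1-ene) | C=CCBr | starting material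
3 | 3-(allyloxy)-2-bromophenol | C=CCOc1cccc(O)c1Br | intermediate
4 | 1-(allyloxy)-2-bromo-3-(methoxymethoxy)benzene | C=CCOc1cccc(OCOC)c1Br | intermediate
5 | 6-allyl-2-bromo-3-(methoxymethoxy)phenol | C=CCc1ccc(OCOC)c(Br)c1O | intermediate
6 | [6-allyl-2-bromo-3-(methoxymethoxy)phenoxy]trimethylsilane | C=CCc1ccc(OCOC)c(Br)c1O[Si](C)(C)C | intermediate
7 | lithium 6-allyl-3-(methoxymethoxy)-2-(trimethylsilyl)phenoxide | [Li+].[O-]c1c(CC=C)ccc(OCOC)c1[Si](C)(C)C | intermediate
8 | 6-allyl-3-(methoxymethoxy)-2-(trimethylsilyl)phenyl trifluoromethanesulfonate | C=CCc1ccc(OCOC)c([Si](C)(C)C)c1OS(=O)(=O)C(F)(F)F | intermediate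
9 | 3-(methoxymethoxy)-6-(2-oxoethyl)-2-(trimethylsilyl)phenyl trifluoromethanesulfonate | O=CCc1ccc(OCOC)c([Si](C)(C)C)c1OS(=O)(=O)C(F)(F)F | intermediate
10 | 6-(2,2-dimethoxyethyl)-3-(methoxymethoxy)-2-(trimethylsilyl)phenyl trifluoromethanesulfonate | COC(OC)Cc1ccc(OCOC)c([Si](C)(C)C)c1OS(=O)(=O)C(F)(F)F | intermediate
11 | 3-methylbut-2-enal | CC(C)=CC=O | starting material
12 | 3-(2,2-dimethoxyethyl)-6-(methoxymethoxy)benzyne (1,2-didehydrobenzene) | COC(OC)CC1=CC=C(OCOC)C#C1 | intermediate
13 | 6-(2,2-dimethoxyethyl)-3-(methoxymethoxy)-2-(2-methylprop-1-en-1-yl)-2H-benzo[b]oxete (racemic, transient) | COC(OC)Cc1ccc(OCOC)c2C(C=C(C)C)Oc12 | intermediate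
14 | 2-(2,2-dimethoxyethyl)-5-(methoxymethoxy)-6-(3-methylbut-2-en-1-ylidene)cyclohexa-2,4-dien-1-one (exocyclic geometry not fixed) | COC(OC)CC1=CC=C(OCOC)C(=CC=C(C)C)C1=O | intermediate
15 | 8-(2,2-dimethoxyethyl)-5-(methoxymethoxy)-2,2-dimethyl-2H-chromene | COC(OC)Cc1ccc(OCOC)c2c1OC(C)(C)C=C2 | intermediate
16 | 2-[5-(methoxymethoxy)-2,2-dimethyl-2H-chromen-8-yl]acetaldehyde | O=CCc1ccc(OCOC)c2c1OC(C)(C)C=C2 | intermediate
17 | phloroglucinol (benzene-1,3,5-triol) | Oc1cc(O)cc(O)c1 | starting material
18 | 1,3,5-tris(methoxymethoxy)benzene | COCOc1cc(OCOC)cc(OCOC)c1 | intermediate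
19 | prenyl bromide (1-bromo-3-methylbut-2-ene) | CC(C)=CCBr | starting material
20 | [2,4,6-tris(methoxymethoxy)phenyl]lithium | [Li]c1c(OCOC)cc(OCOC)cc1OCOC | intermediate
21 | 1,3,5-tris(methoxymethoxy)-2-(3-methylbut-2-en-1-yl)benzene | COCOc1cc(OCOC)c(CC=C(C)C)c(OCOC)c1 | intermediate
22 | [2,4,6-tris(methoxymethoxy)-3-(3-methylbut-2-en-1-yl)phenyl]lithium | [Li]c1c(OCOC)cc(OCOC)c(CC=C(C)C)c1OCOC | intermediate
23 | 1,3,5-tris(methoxymethoxy)-2,4-bis(3-methylbut-2-en-1-yl)benzene | COCOc1cc(OCOC)c(CC=C(C)C)c(OCOC)c1CC=C(C)C | intermediate
24 | [2,4,6-tris(methoxymethoxy)-3,5-bis(3-methylbut-2-en-1-yl)phenyl]lithium | [Li]c1c(OCOC)c(CC=C(C)C)c(OCOC)c(CC=C(C)C)c1OCOC | intermediate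
25 | dichloro[2,4,6-tris(methoxymethoxy)-3,5-bis(3-methylbut-2-en-1-yl)phenyl]cerium | Cl[Ce](Cl)c1c(OCOC)c(CC=C(C)C)c(OCOC)c(CC=C(C)C)c1OCOC | intermediate
26 | 2-[5-(methoxymethoxy)-2,2-dimethyl-2H-chromen-8-yl]-1-[2,4,6-tris(methoxymethoxy)-3,5-bis(3-methylbut-2-en-1-yl)phenyl]ethan-1-ol (racemic) | COCOc1c(CC=C(C)C)c(OCOC)c(C(O)Cc2ccc(OCOC)c3c2OC(C)(C)C=C3)c(OCOC)c1CC=C(C)C | intermediate
27 | 2-[5-(methoxymethoxy)-2,2-dimethyl-2H-chromen-8-yl]-1-[2,4,6-tris(methoxymethoxy)-3,5-bis(3-methylbut-2-en-1-yl)phenyl]ethan-1-one | COCOc1c(CC=C(C)C)c(OCOC)c(C(=O)Cc2ccc(OCOC)c3c2OC(C)(C)C=C3)c(OCOC)c1CC=C(C)C | intermediate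
28 | 3-(dimethylamino)-2-[5-(methoxymethoxy)-2,2-dimethyl-2H-chromen-8-yl]-1-[2,4,6-tris(methoxymethoxy)-3,5-bis(3-methylbut-2-en-1-yl)phenyl]prop-2-en-1-one (geometry not controlled) | COCOc1c(CC=C(C)C)c(OCOC)c(C(=O)C(=CN(C)C)c2ccc(OCOC)c3c2OC(C)(C)C=C3)c(OCOC)c1CC=C(C)C | intermediate
29 | Kanzonol L, 5,7-dihydroxy-3-(5-hydroxy-2,2-dimethyl-2H-chromen-8-yl)-6,8-bis(3-methylbut-2-en-1-yl)-4H-chromen-4-one (no stereocentre) | CC(C)=CCc1c(O)c(CC=C(C)C)c2occ(-c3ccc(O)c4c3OC(C)(C)C=C4)c(=O)c2c1O | target

## Step count and least certain steps

Total: 14 steps. Longest linear sequence: 11 steps (steps 1–7, then 11–14). The ring A branch (steps 8–10) joins at step 11.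

Step 6 (key step). The aryne may be captured by an acetal oxygen of its own side chain through a five-membered transition state, a process that dilution does not suppress. Fluoride may also induce self-condensation of 11, and the C1' chain may erode the regiocontrol exerted by the C4' oxygen. The fallback leaves the aryne altogether. From 5, bromine–lithium exchange with n-BuLi (2.2 equiv, THF, −78 °C) and protonation would give 2-allyl-5-(methoxymethoxy)phenol F1. O-Alkylation with 3-chloro-3-methylbut-1-yne (DBU, CuCl2 catalytic, MeCN, 0 °C) would give 1-allyl-4-(methoxymethoxy)-2-[(2-methylbut-3-yn-2-yl)oxy]benzene F2. Cleavage of the terminal alkene (OsO4 catalytic, NaIO4, 2,6-lutidine, dioxane/water) and acetalisation (HC(OMe)3, PPTS, MeOH) would give 1-(2,2-dimethoxyethyl)-4-(methoxymethoxy)-2-[(2-methylbut-3-yn-2-yl)oxy]benzene F3. Heating F3 in N,N-diethylaniline at about 180 °C would bring about propargyl Claisen rearrangement to the only free ortho carbon (C3'), 1,5-hydrogen shift and oxa-6π closure, and the route is rejoined at 15.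

Step 11. The hindered aryl metal may take a proton from the enolisable aldehyde and not add to it, and the lithiation of 23 may be incomplete. The fallback replaces carbonyl addition by a coupling with a non-basic aryl metal. From 16, Pinnick oxidation (NaClO2, NaH2PO4, 2-methylbut-2-ene, t-BuOH/water) would give [5-(methoxymethoxy)-2,2-dimethyl-2H-chromen-8-yl]acetic acid F4, and 1-chloro-N,N,2-trimethylprop-1-en-1-amine would convert it under neutral conditions into [5-(methoxymethoxy)-2,2-dimethyl-2H-chromen-8-yl]acetyl chloride F5. Aryllithium 24 would be transmetalated with ZnCl2 to chloro[2,4,6-tris(methoxymethoxy)-3,5-bis(3-methylbut-2-en-1-yl)phenyl]zinc F6. Negishi acylation of F6 with F5, catalysed by Pd(PPh3)4 (zerovalent palladium) in THF, would give 27 directly, by-passing 26 and step 12.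

Step 14. The freed phenols may add to the neighbouring prenyl double bonds under acid (chroman formation), acid may add across the chromene double bond, the aminomethylene carbon may be lost by solvolysis before a phenol is free, or the hindered acetals may be cleaved incompletely. The fallback removes the acetals without protic acid and closes ring C afterwards under neutral conditions. From 27, TMSOTf and 2,2'-bipyridyl (CH2Cl2, 0 °C → rt) would exchange the four methoxymethyl groups for silyl groups, giving 2-{2,2-dimethyl-5-[(trimethylsilyl)oxy]-2H-chromen-8-yl}-1-{3,5-bis(3-methylbut-2-en-1-yl)-2,4,6-tris[(trimethylsilyl)oxy]phenyl}ethan-1-one F7. Water would cleave F7 to 2-(5-hydroxy-2,2-dimethyl-2H-chromen-8-yl)-1-[2,4,6-trihydroxy-3,5-bis(3-methylbut-2-en-1-yl)phenyl]ethan-1-one F8. F8 with N,N-dimethylformamide dimethyl acetal in THF at 40–50 °C would then form the enaminone and cyclise, returning to the route at 29.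

Step 10. Deprotonation may occur at the doubly activated prenyl CH2 in place of the ring position, and alkylation may proceed with allylic transposition. The fallback avoids lithiation in the presence of a prenyl group and replaces steps 8–10. From 17, C-alkylation of the phenoxide with 19 (2 equiv, aqueous KOH, 0 °C) would give 2,4-bis(3-methylbut-2-en-1-yl)benzene-1,3,5-triol F9 after separation from mono- and tri-alkylated material. NaH and chloromethyl methyl ether in DMF would then give 23, where the route is rejoined.

Step 7. The aryl methoxymethyl ether may be partly lost, the chromene may be hydrated under acid, and the aldehyde may self-condense. The fallback carries the side chain in a form that is unmasked without acid. From 8, ozonolysis with NaBH4 work-up would give 6-(2-hydroxyethyl)-3-(methoxymethoxy)-2-(trimethylsilyl)phenyl trifluoromethanesulfonate F10, and acetylation (Ac2O, pyridine) would give 2-[4-(methoxymethoxy)-2-{[(trifluoromethyl)sulfonyl]oxy}-3-(trimethylsilyl)phenyl]ethyl acetate F11. The aryne coupling with 11 under the conditions of step 6 would give 2-[5-(methoxymethoxy)-2,2-dimethyl-2H-chromen-8-yl]ethyl acetate F12. An ester oxygen is too poor a nucleophile to intercept the aryne, so this variant also answers the first failure mode of step 6. K2CO3 in methanol would give 2-[5-(methoxymethoxy)-2,2-dimethyl-2H-chromen-8-yl]ethan-1-ol F13, and Dess–Martin oxidation would return to the route at 16.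

## Further compounds

F1 | step 6 | 2-allyl-5-(methoxymethoxy)phenol | C=CCc1ccc(OCOC)cc1O
F2 | step 6 | 1-allyl-4-(methoxymethoxy)-2-[(2-methylbut-3-yn-2-yl)oxy]benzene | C=CCc1ccc(OCOC)cc1OC(C)(C)C#C
F3 | step 6 | 1-(2,2-dimethoxyethyl)-4-(methoxymethoxy)-2-[(2-methylbut-3-yn-2-yl)oxy]benzene | COC(OC)Cc1ccc(OCOC)cc1OC(C)(C)C#C
F4 | step 11 | [5-(methoxymethoxy)-2,2-dimethyl-2H-chromen-8-yl]acetic acid | OC(=O)Cc1ccc(OCOC)c2c1OC(C)(C)C=C2
F5 | step 11 | [5-(methoxymethoxy)-2,2-dimethyl-2H-chromen-8-yl]acetyl chloride | O=C(Cl)Cc1ccc(OCOC)c2c1OC(C)(C)C=C2
F6 | step 11 | chloro[2,4,6-tris(methoxymethoxy)-3,5-bis(3-methylbut-2-en-1-yl)phenyl]zinc | Cl[Zn]c1c(OCOC)c(CC=C(C)C)c(OCOC)c(CC=C(C)C)c1OCOC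
F7 | step 14 | 2-{2,2-dimethyl-5-[(trimethylsilyl)oxy]-2H-chromen-8-yl}-1-{3,5-bis(3-methylbut-2-en-1-yl)-2,4,6-tris[(trimethylsilyl)oxy]phenyl}ethan-1-one | C[Si](C)(C)Oc1c(CC=C(C)C)c(O[Si](C)(C)C)c(C(=O)Cc2ccc(O[Si](C)(C)C)c3c2OC(C)(C)C=C3)c(O[Si](C)(C)C)c1CC=C(C)C
F8 | step 14 | 2-(5-hydroxy-2,2-dimethyl-2H-chromen-8-yl)-1-[2,4,6-trihydroxy-3,5-bis(3-methylbut-2-en-1-yl)phenyl]ethan-1-one | CC(C)=CCc1c(O)c(CC=C(C)C)c(O)c(C(=O)Cc2ccc(O)c3c2OC(C)(C)C=C3)c1O
F9 | step 10 | 2,4-bis(3-methylbut-2-en-1-yl)benzene-1,3,5-triol | CC(C)=CCc1c(O)cc(O)c(CC=C(C)C)c1O
F10 | step 7 | 6-(2-hydroxyethyl)-3-(methoxymethoxy)-2-(trimethylsilyl)phenyl trifluoromethanesulfonate | OCCc1ccc(OCOC)c([Si](C)(C)C)c1OS(=O)(=O)C(F)(F)F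
F11 | step 7 | 2-[4-(methoxymethoxy)-2-{[(trifluoromethyl)sulfonyl]oxy}-3-(trimethylsilyl)phenyl]ethyl acetate | CC(=O)OCCc1ccc(OCOC)c([Si](C)(C)C)c1OS(=O)(=O)C(F)(F)F
F12 | step 7 | 2-[5-(methoxymethoxy)-2,2-dimethyl-2H-chromen-8-yl]ethyl acetate | CC(=O)OCCc1ccc(OCOC)c2c1OC(C)(C)C=C2
F13 | step 7 | 2-[5-(methoxymethoxy)-2,2-dimethyl-2H-chromen-8-yl]ethan-1-ol | OCCc1ccc(OCOC)c2c1OC(C)(C)C=C2
A1 | alternative 1 | 4'-O-triisopropylsilyl Kanzonol L | CC(C)=CCc1c(O)c(CC=C(C)C)c2occ(-c3ccc(O[Si](C(C)C)(C(C)C)C(C)C)c4c3OC(C)(C)C=C4)c(=O)c2c1O
A2 | alternative 1 | 4-{(E)-2-[2,2-dimethyl-5-(triisopropylsilyloxy)-2H-chromen-8-yl]ethenyl}morpholine | CC(C)[Si](Oc1ccc(/C=C/N2CCOCC2)c2OC(C)(C)C=Cc12)(C(C)C)C(C)C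
A3 | alternative 1 | 2,4,6-triacetoxy-3,5-bis(3-methylbut-2-en-1-yl)benzoyl chloride | CC(=O)Oc1c(CC=C(C)C)c(OC(C)=O)c(C(=O)Cl)c(OC(C)=O)c1CC=C(C)C
A4 | alternative 2 | 3-[2-hydroxy-3-(3-methylbut-2-enyl)-4-(triisopropylsilyloxy)phenyl]-5,7-bis(methoxymethoxy)-6,8-bis(3-methylbut-2-enyl)chromen-4-one | CC(C)=CCc1c(O)c(-c2coc3c(CC=C(C)C)c(OCOC)c(CC=C(C)C)c(OCOC)c3c2=O)ccc1O[Si](C(C)C)(C(C)C)C(C)C
A5 | alternative 2 | 3-[(E)-4-diazo-3-oxobut-1-en-1-yl]-5,7-bis(methoxymethoxy)-6,8-bis(3-methylbut-2-enyl)chromen-4-one | CC(C)=CCc1c(OCOC)c(CC=C(C)C)c2occ(/C=C/C(=O)C=[N+]=[N-])c(=O)c2c1OCOC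
A6 | alternative 2 | triisopropyl[(5-methylhex-4-en-1-yn-1-yl)oxy]silane | CC(C)=CCC#CO[Si](C(C)C)(C(C)C)C(C)C
A7 | alternative 3 | 1-[2,6-dihydroxy-4-(methoxymethoxy)-3,5-bis(3-methylbut-2-enyl)phenyl]-2-[5-(methoxymethoxy)-2,2-dimethyl-2H-chromen-8-yl]ethanone | CC(C)=CCc1c(O)c(C(=O)Cc2ccc(OCOC)c3c2OC(C)(C)C=C3)c(O)c(CC=C(C)C)c1OCOC
A8 | alternative 3 | 1-[4-(methoxymethoxy)-2,6-bis(2-methylbut-3-en-2-yloxy)phenyl]-2-[5-(methoxymethoxy)-2,2-dimethyl-2H-chromen-8-yl]ethanone | C=CC(C)(C)Oc1cc(OCOC)cc(OC(C)(C)C=C)c1C(=O)Cc1ccc(OCOC)c2c1OC(C)(C)C=C2
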